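## Retrosynthetic overview

1. Isoflavan numbering is used (O1, C2, C3, C4, C4a, C5–C8, C8a; ring B primed; ring C is the pyran ring). Target 17 ⇐ 7-O-TIPS ether 16 ⇐ (cross-metathesis) 3'-allyl phenol 15 ⇐ (aromatic Claisen) 2'-O-allyl ether 13. The allyl group that protects O2' through the key step thus becomes three carbons of the prenyl chain.
2. 13 ⇐ lactol 11 (C2–OH removed by ionic hydrogenation) ⇐ phenol 2 (ring A) + 2-arylacrolein 9 (ring B plus C2–C3–C4). Ring C is cut at O1–C2 and C4–C4a and made in one amine-catalysed cascade of Friedel–Crafts conjugate addition, enantioselective protonation and hemiacetalisation, which also sets C3.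
3. Enabling feature: C4a is the ortho carbon of a phloroglucinol-type phenol (between C8a–O1 and C5–OMe), so O1/C4a act as a 1,3-C,O-bis-nucleophile. The only stereocentre, C3, is a C–H flanked by two CH2 groups (C2 and C4), so an α-aryl acrolein (β-CH2 → C4, CHO → C2) fits as the 1,3-bis-electrophile and C3 is created by protonation.
4. Fragments: 2 from 5-methoxyresorcinol by mono-silylation (the TIPS group steers the site of C-alkylation); 9 from 2-bromo-5-methoxyphenol by O-allylation, Br–Li exchange/acylation with ethyl diethoxyacetate, Wittig methylenation and acetal hydrolysis.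
5. Ring order: rings A and B are bought as arenes; ring C is the only ring formed (step 6).

Key step: step 6

Assumption: the (S)-configured diamine salt is taken to protonate the Si face of the enamine carbon that becomes C3 (giving 3R); if the sense proves opposite, the (R)-diamine is used with no other change.

## Route

Step 1
Reactants: 1 5-methoxyresorcinol
Product: 2 3-methoxy-5-[(triisopropylsilyl)oxy]phenol
Conditions: TIPSCl (1.0 equiv), imidazole, DMF, 0 °C → rt
Reagents that add atoms: triisopropylsilyl chloride, CC(C)[Si](Cl)(C(C)C)C(C)C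
Why: Statistical mono-O-silylation of a symmetric diol; the bis-silyl ether and unreacted 1 should be separable and 1 can be recycled.

Step 2
Reactants: 3 2-bromo-5-methoxyphenol
Product: 4 1-bromo-4-methoxy-2-(prop-2-en-1-yloxy)benzene
Conditions: allyl bromide, K2CO3, acetone, reflux
Reagents that add atoms: allyl bromide, C=CCBr
Why: Williamson ether synthesis on the only phenolic OH; the allyl ether serves as protecting group now and as latent C-allyl group later.

Step 3
Reactants: 4 1-bromo-4-methoxy-2-(prop-2-en-1-yloxy)benzene; 5 ethyl 2,2-diethoxyacetate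
Product: 7 2,2-diethoxy-1-[4-methoxy-2-(prop-2-en-1-yloxy)phenyl]ethan-1-one, via aryllithium 6 (not isolated)
Conditions: n-BuLi, THF, −78 °C; then 5, −78 → −40 °C; H2O
Reagents that add atoms: none
Why: Bromine–lithium exchange followed by acylation of the aryllithium with an α,α-dialkoxy ester, whose chelated tetrahedral lithium adduct should resist a second addition; at −78 °C the ortho-lithiated allyl ether should neither cyclise nor rearrange.

Step 4
Reactants: 7 2,2-diethoxy-1-[4-methoxy-2-(prop-2-en-1-yloxy)phenyl]ethan-1-one
Product: 8 1-(3,3-diethoxyprop-1-en-2-yl)-4-methoxy-2-(prop-2-en-1-yloxy)benzene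
Conditions: Ph3PCH3Br, KOtBu, THF, 0 °C → rt
Reagents that add atoms: methyltriphenylphosphonium bromide, C[P+](c1ccccc1)(c1ccccc1)c1ccccc1.[Br-]
Why: Wittig methylenation of an aryl ketone with the unstabilised ylide; the acetal and the allyl ether are inert to it.

Step 5
Reactants: 8 1-(3,3-diethoxyprop-1-en-2-yl)-4-methoxy-2-(prop-2-en-1-yloxy)benzene
Product: 9 2-[4-methoxy-2-(prop-2-en-1-yloxy)phenyl]prop-2-enal
Conditions: PPTS (cat.), acetone/H2O (9:1), rt; used at once
Reagents that add atoms: water, O
Why: Mild acid hydrolysis of an acetal that ionises easily through an allyl-stabilised oxocarbenium ion; the allyl aryl ether is stable, and the enal is carried on directly because 2-arylacroleins dimerise and polymerise on storage.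

Step 6
Reactants: 2 3-methoxy-5-[(triisopropylsilyl)oxy]phenol; 9 2-[4-methoxy-2-(prop-2-en-1-yloxy)phenyl]prop-2-enal
Product: 11 (3R)-5-methoxy-3-[4-methoxy-2-(prop-2-en-1-yloxy)phenyl]-7-[(triisopropylsilyl)oxy]chroman-2-ol (lactol as C2 epimers), via hydroxy aldehyde 10 (not isolated)
Conditions: (S)-N1,N1-diethyl-3,3-dimethylbutane-1,2-diamine·CF3SO3H (20 mol %), CHCl3, 0 °C
Reagents that add atoms: none
Why: Proposed new method: the primary amine of the catalyst should condense with 9 to an iminium ion, C2 of phenol 2 should add to its unsubstituted β-CH2 (Friedel–Crafts conjugate addition, forming C4–C4a), the resulting enamine should be protonated at the future C3 by the pendant Et2NH+ group of the catalyst, and hydrolysis should release hydroxy aldehyde 10, whose phenolic OH adds to the aldehyde (forming O1–C2) to give lactol 11. The closest known reaction types are the amine-catalysed Friedel–Crafts alkylation/hemiacetalisation of electron-rich phenols and naphthols with enals to chroman-2-ols and the chiral primary-amine-catalysed Friedel–Crafts addition of indoles to α-substituted acroleins with enantioselective enamine protonation; their combination on a phenol and an α-aryl acrolein is the new element. Ring C closes by 6-exo-trig addition of O1 to the aldehyde carbon after the intermolecular C–C bond formation. C3 is set by catalyst control: the stereocentre bearing the tert-butyl group next to the enamine nitrogen should fix the face (Si) to which the intramolecular ammonium proton is delivered, while the C2 hydroxyl forms as an epimeric mixture that is removed in step 7. The step needs site selectivity on ring A (the TIPS ether should shield C4 and C6 of 2 and block a second alkylation, leaving C2 between OH and OMe), C- over O-alkylation (oxa-Michael addition is reversible, C-alkylation is made irreversible by rearomatisation) and 1,4- over 1,2-addition (the β-carbon is unsubstituted and the iminium carbon is screened by the twisted ortho-substituted aryl group). Retention of the new configuration should be secured by capture of the α-aryl aldehyde as the lactol, which withdraws it from renewed enamine formation.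

Step 7
Reactants: 11 (3R)-5-methoxy-3-[4-methoxy-2-(prop-2-en-1-yloxy)phenyl]-7-[(triisopropylsilyl)oxy]chroman-2-ol
Product: 13 (3R)-5-methoxy-3-[4-methoxy-2-(prop-2-en-1-yloxy)phenyl]-7-[(triisopropylsilyl)oxy]chroman, via oxocarbenium ion 12 (not isolated)
Conditions: Et3SiH, BF3·OEt2, CH2Cl2, −78 → −30 °C
Reagents that add atoms: none
Why: Ionic hydrogenation of a lactol: BF3 should ionise C2–OH to the cyclic oxocarbenium ion, which excess silane reduces at low temperature faster than it can lose the C3 proton, so the O1–C2 bond and the C3 configuration are kept; aryl silyl, allyl and methyl ethers tolerate these conditions.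

Step 8
Reactants: 13 (3R)-5-methoxy-3-[4-methoxy-2-(prop-2-en-1-yloxy)phenyl]-7-[(triisopropylsilyl)oxy]chroman
Product: 15 3-methoxy-6-{(3R)-5-methoxy-7-[(triisopropylsilyl)oxy]chroman-3-yl}-2-(prop-2-en-1-yl)phenol, via ortho-dienone 14 (not isolated)
Conditions: PhNEt2, 195 °C, sealed tube, argon
Reagents that add atoms: none
Why: Aromatic Claisen [3,3]-sigmatropic rearrangement; of the two positions ortho to O2' only C3' carries hydrogen (C1' bears the chroman), so the allyl group should arrive at C3' and the dienone tautomerise to the phenol, with the remote C3 stereocentre untouched.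

Step 9
Reactants: 15 3-methoxy-6-{(3R)-5-methoxy-7-[(triisopropylsilyl)oxy]chroman-3-yl}-2-(prop-2-en-1-yl)phenol
Product: 16 3-methoxy-6-{(3R)-5-methoxy-7-[(triisopropylsilyl)oxy]chroman-3-yl}-2-(3-methylbut-2-en-1-yl)phenol
Conditions: second-generation Grubbs catalyst (5 mol %), 2-methyl-2-butene/CH2Cl2, 40 °C
Reagents that add atoms: 2-methyl-2-butene, CC=C(C)C
Why: Olefin cross-metathesis of a terminal allyl arene with excess 2-methyl-2-butene, the standard conversion of an ortho-allylphenol into an ortho-prenylphenol; the trisubstituted product olefin is unreactive to further metathesis and has no E/Z issue.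

Step 10
Reactants: 16 3-methoxy-6-{(3R)-5-methoxy-7-[(triisopropylsilyl)oxy]chroman-3-yl}-2-(3-methylbut-2-en-1-yl)phenol
Product: 17 (3R)-3-[2-hydroxy-4-methoxy-3-(3-methylbut-2-en-1-yl)phenyl]-5-methoxychroman-7-ol (CNP0119532.1)
Conditions: TBAF, AcOH, THF, 0 °C
Reagents that add atoms: none
Why: Fluoride-mediated cleavage of the aryl silyl ether under buffered, acid-free conditions, which should leave the ortho-prenylphenol uncyclised and the electron-rich phenols unoxidised.

## Compound list

1 | 5-methoxyresorcinol (5-methoxybenzene-1,3-diol) | COc1cc(O)cc(O)c1 | starting material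
2 | 3-methoxy-5-[(triisopropylsilyl)oxy]phenol | COc1cc(O)cc(O[Si](C(C)C)(C(C)C)C(C)C)c1 | intermediate
3 | 2-bromo-5-methoxyphenol | COc1ccc(Br)c(O)c1 | starting material
4 | 1-bromo-4-methoxy-2-(prop-2-en-1-yloxy)benzene | C=CCOc1cc(OC)ccc1Br | intermediate
5 | ethyl 2,2-diethoxyacetate | CCOC(=O)C(OCC)OCC | starting material
6 | [4-methoxy-2-(prop-2-en-1-yloxy)phenyl]lithium | [Li]c1ccc(OC)cc1OCC=C | intermediate
7 | 2,2-diethoxy-1-[4-methoxy-2-(prop-2-en-1-yloxy)phenyl]ethan-1-one | CCOC(OCC)C(=O)c1ccc(OC)cc1OCC=C | intermediate
8 | 1-(3,3-diethoxyprop-1-en-2-yl)-4-methoxy-2-(prop-2-en-1-yloxy)benzene | CCOC(OCC)C(=C)c1ccc(OC)cc1OCC=C | intermediate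
9 | 2-[4-methoxy-2-(prop-2-en-1-yloxy)phenyl]prop-2-enal | C=C(C=O)c1ccc(OC)cc1OCC=C | intermediate
10 | (2R)-3-{2-hydroxy-6-methoxy-4-[(triisopropylsilyl)oxy]phenyl}-2-[4-methoxy-2-(prop-2-en-1-yloxy)phenyl]propanal | COc1cc(O[Si](C(C)C)(C(C)C)C(C)C)cc(O)c1C[C@H](c1ccc(OC)cc1OCC=C)C=O | intermediate
11 | (3R)-5-methoxy-3-[4-methoxy-2-(prop-2-en-1-yloxy)phenyl]-7-[(triisopropylsilyl)oxy]chroman-2-ol (C2 epimers) | COc1cc(O[Si](C(C)C)(C(C)C)C(C)C)cc2c1C[C@H](c1ccc(OC)cc1OCC=C)C(O)O2 | intermediate
12 | (3R)-5-methoxy-3-[4-methoxy-2-(prop-2-en-1-yloxy)phenyl]-7-[(triisopropylsilyl)oxy]-3,4-dihydrochromenylium (cyclic oxocarbenium ion) | COc1cc(O[Si](C(C)C)(C(C)C)C(C)C)cc2c1C[C@H](c1ccc(OC)cc1OCC=C)C=[O+]2 | intermediate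
13 | (3R)-5-methoxy-3-[4-methoxy-2-(prop-2-en-1-yloxy)phenyl]-7-[(triisopropylsilyl)oxy]chroman | COc1cc(O[Si](C(C)C)(C(C)C)C(C)C)cc2c1C[C@H](c1ccc(OC)cc1OCC=C)CO2 | intermediate
14 | 5-methoxy-2-{(3R)-5-methoxy-7-[(triisopropylsilyl)oxy]chroman-3-yl}-6-(prop-2-en-1-yl)cyclohexa-2,4-dien-1-one (C6 epimers) | COc1cc(O[Si](C(C)C)(C(C)C)C(C)C)cc2c1C[C@H](C1=CC=C(OC)C(CC=C)C1=O)CO2 | intermediate
15 | 3-methoxy-6-{(3R)-5-methoxy-7-[(triisopropylsilyl)oxy]chroman-3-yl}-2-(prop-2-en-1-yl)phenol | COc1cc(O[Si](C(C)C)(C(C)C)C(C)C)cc2c1C[C@H](c1ccc(OC)c(CC=C)c1O)CO2 | intermediate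
16 | 3-methoxy-6-{(3R)-5-methoxy-7-[(triisopropylsilyl)oxy]chroman-3-yl}-2-(3-methylbut-2-en-1-yl)phenol | COc1cc(O[Si](C(C)C)(C(C)C)C(C)C)cc2c1C[C@H](c1ccc(OC)c(CC=C(C)C)c1O)CO2 | intermediate
17 | (3R)-3-[2-hydroxy-4-methoxy-3-(3-methylbut-2-en-1-yl)phenyl]-5-methoxychroman-7-ol | COc1cc(O)cc2c1C[C@H](c1ccc(OC)c(CC=C(C)C)c1O)CO2 | target

## Step count and risks

Total step count: 10. Longest linear sequence: 9 steps (3 → 17, steps 2–10).

Steps most likely to fail:

1. Step 6 (Proposed new method). What may go wrong: poor facial selectivity in the enamine protonation, erosion of the C3 configuration through renewed enamine formation from the ring-opened aldehyde, or C-alkylation at a shielded ring position. Fallback with known chemistry, setting out from 2 and 9 and returning at 13: 2 and 9 are joined without enantiocontrol by Brønsted-acid-catalysed Friedel–Crafts conjugate addition/hemiacetalisation (diphenyl phosphate, CH2Cl2, rt) to the racemic lactol F1. F1 is then subjected to dynamic kinetic resolution by asymmetric hydrogenation of its ring-opened α-aryl aldehyde form (H2, RuCl2(SDP)(DPEN) with matched ligands of the enantiomeric series required for the (2R) product, KOtBu, i-PrOH, rt). The aldehyde racemises through its enolate while one enantiomer is reduced, and the catalyst class leaves the isolated alkene alone, which should give the (R)-diol F2. Mitsunobu etherification (PPh3, DIAD, THF, 0 °C) between the phenolic oxygen and the primary carbinol carbon then closes ring C and gives 13.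

2. Step 7. What may go wrong: loss of configuration at C3 by deprotonation of the oxocarbenium ion to the 4H-chromene and reprotonation, or reduction of the ring-opened aldehyde in place of the oxocarbenium ion. Fallback, setting out from 11 and returning at 13: NaBH4 (MeOH/THF, 0 °C) reduces the aldehyde that is in equilibrium with the lactol, without any cationic intermediate, to the (R)-diol F3 (the same structure as F2). Mitsunobu ring closure (PPh3, DIAD, THF, 0 °C) then gives 13.

3. Step 8. What may go wrong: unselective or incomplete sigmatropic shift at high temperature, that is migration on to the para position by way of the substituted ortho carbon, addition of the new phenol to the allyl double bond, or thermal loss of the silyl ether. Fallback, setting out from 13 and returning at 16: the allyl ether is cleaved with Pd(PPh3)4 and morpholine (THF, rt) to the phenol F4. Its sodium phenoxide (NaH, toluene) is then C-alkylated with prenyl bromide (CC(C)=CCBr) in the non-polar medium at the only free ortho position, C3', which gives 16 directly and bypasses 15 and the cross-metathesis.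

Further compounds

F1 | step 6 | rac-5-methoxy-3-[4-methoxy-2-(prop-2-en-1-yloxy)phenyl]-7-[(triisopropylsilyl)oxy]chroman-2-ol | COc1cc(O[Si](C(C)C)(C(C)C)C(C)C)cc2c1CC(c1ccc(OC)cc1OCC=C)C(O)O2
F2 | step 6 | (2R)-3-{2-hydroxy-6-methoxy-4-[(triisopropylsilyl)oxy]phenyl}-2-[4-methoxy-2-(prop-2-en-1-yloxy)phenyl]propan-1-ol | COc1cc(O[Si](C(C)C)(C(C)C)C(C)C)cc(O)c1C[C@H](c1ccc(OC)cc1OCC=C)CO
F3 | step 7 | (2R)-3-{2-hydroxy-6-methoxy-4-[(triisopropylsilyl)oxy]phenyl}-2-[4-methoxy-2-(prop-2-en-1-yloxy)phenyl]propan-1-ol | COc1cc(O[Si](C(C)C)(C(C)C)C(C)C)cc(O)c1C[C@H](c1ccc(OC)cc1OCC=C)CO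
F4 | step 8 | 5-methoxy-2-{(3R)-5-methoxy-7-[(triisopropylsilyl)oxy]chroman-3-yl}phenol | COc1cc(O[Si](C(C)C)(C(C)C)C(C)C)cc2c1C[C@H](c1ccc(OC)cc1O)CO2
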